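**Plan**

- Cuts: (a) the C8–CH2 bond of the prenyl group, traced back to a 5‑O‑prenyl ether (para‑Claisen–Cope); (b) the C2–C1′ bond together with O1–C2 of the pyranone ring, giving an aryl ethynyl ketone (ring A) and an iodochromene (ring B); (c) C4–C4a of the chromene, traced back to an aryl 1,1‑dimethylpropargyl ether.
- Enabling feature: C2 is the β‑carbon of the vinylogous ester O1–C2=C3–C4=O of ring C. At the ynone oxidation level it is a terminal sp C–H, so it can be coupled to C1′ by Pd/Cu, and once arylated it is the Michael terminus for the phenolic O1.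
- Forward order: ring A comes from 2,4,6‑trihydroxybenzaldehyde; the chromene ring is built on the B fragment by a thermal Claisen cascade; fragment union and ring C are made in one pot; the prenyl group then moves O5 → C6 → C8.
- Regiocontrol: the O‑prenyl group sits on the second ortho oxygen, so ring C can close through one oxygen only, and that same group ends up at C8.
- Stereochemistry: the target is achiral; the only stereocentre on the route (carbinol of 6) is racemic and is erased by oxidation.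

Key step: step 9

Remark: the target has no stereocentre and no stereogenic double bond, so none of the SMILES carries a stereodescriptor.

**Step 1**
Reactants: 1 2,4,6‑trihydroxybenzaldehyde
Product: 2 2‑hydroxy‑4,6‑bis{[tri(propan‑2‑yl)silyl]oxy}benzaldehyde
Conditions: TIPSCl (2.1 equiv), imidazole, DMF, 0 °C → rt
Reagents that add atoms: chlorotri(propan‑2‑yl)silane (TIPSCl), CC(C)[Si](Cl)(C(C)C)C(C)C
Why: Phenol silylation should take the para hydroxyl and one ortho hydroxyl, while the last ortho hydroxyl is held in the hydrogen bond to the formyl group and stays free.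

**Step 2**
Reactants: 2 2‑hydroxy‑4,6‑bis{[tri(propan‑2‑yl)silyl]oxy}benzaldehyde; 3 3‑methylbut‑2‑en‑1‑ol (prenol)
Product: 4 2‑[(3‑methylbut‑2‑en‑1‑yl)oxy]‑4,6‑bis{[tri(propan‑2‑yl)silyl]oxy}benzaldehyde
Conditions: PPh3, DIAD, THF, 0 °C → rt
Reagents that add atoms: none
Why: Mitsunobu etherification of the acidic chelated phenol with the primary allylic alcohol should proceed by SN2 at the prenyl CH2 under neutral conditions that leave the aryl silyl ethers untouched.

**Step 3**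
Reactants: 4 2‑[(3‑methylbut‑2‑en‑1‑yl)oxy]‑4,6‑bis{[tri(propan‑2‑yl)silyl]oxy}benzaldehyde; 5 ethynylmagnesium bromide
Product: 6 rac‑1‑{2‑[(3‑methylbut‑2‑en‑1‑yl)oxy]‑4,6‑bis{[tri(propan‑2‑yl)silyl]oxy}phenyl}prop‑2‑yn‑1‑ol
Conditions: THF, −78 → 0 °C; then sat. aq NH4Cl
Reagents that add atoms: none
Why: 1,2‑Addition of the small alkynyl Grignard reagent to the hindered aldehyde should give the carbinol as a racemate (the centre is erased in step 4), and the bulky TIPS group with a cold quench should prevent silyl transfer to the new alkoxide.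

**Step 4**
Reactants: 6 rac‑1‑{2‑[(3‑methylbut‑2‑en‑1‑yl)oxy]‑4,6‑bis{[tri(propan‑2‑yl)silyl]oxy}phenyl}prop‑2‑yn‑1‑ol
Product: 7 1‑{2‑[(3‑methylbut‑2‑en‑1‑yl)oxy]‑4,6‑bis{[tri(propan‑2‑yl)silyl]oxy}phenyl}prop‑2‑yn‑1‑one
Conditions: activated MnO2, CH2Cl2, rt
Reagents that add atoms: none
Why: MnO2 oxidation of a benzylic and propargylic alcohol should give the terminal ynone under neutral conditions that spare the prenyl ether and the silyl ethers.

**Step 5**
Reactants: 8 2‑hydroxy‑5‑iodobenzaldehyde; 9 3‑chloro‑3‑methylbut‑1‑yne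
Product: 10 5‑iodo‑2‑[(2‑methylbut‑3‑yn‑2‑yl)oxy]benzaldehyde
Conditions: CuCl2·2H2O (cat.), DBU, MeCN, 0 °C → rt
Reagents that add atoms: none
Why: Copper‑catalysed propargylic etherification (via a copper acetylide/allenylidene of the tertiary chloride) should alkylate the acidic phenol at oxygen to give the tertiary aryl propargyl ether.

**Step 6**
Reactants: 10 5‑iodo‑2‑[(2‑methylbut‑3‑yn‑2‑yl)oxy]benzaldehyde
Product: 12 5‑iodo‑2‑[(2‑methylbut‑3‑yn‑2‑yl)oxy]phenol, via aryl formate 11 (not isolated)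
Conditions: mCPBA, CH2Cl2, rt; then K2CO3 (cat.), MeOH, 0 °C
Reagents that add atoms: 3‑chloroperoxybenzoic acid (mCPBA), OOC(=O)c1cccc(Cl)c1
Why: In this Baeyer–Villiger (Dakin‑type) oxidation the ortho‑alkoxyaryl group should migrate in preference to hydride to give the formate, which is methanolysed to the phenol.

**Step 7**
Reactants: 12 5‑iodo‑2‑[(2‑methylbut‑3‑yn‑2‑yl)oxy]phenol
Product: 13 {5‑iodo‑2‑[(2‑methylbut‑3‑yn‑2‑yl)oxy]phenoxy}tri(propan‑2‑yl)silane
Conditions: TIPSCl, imidazole, DMF, rt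
Reagents that add atoms: chlorotri(propan‑2‑yl)silane (TIPSCl), CC(C)[Si](Cl)(C(C)C)C(C)C
Why: Standard phenol silylation masks the hydroxyl before the thermal step, so that it cannot add to the alkyne or to the intermediates of the rearrangement.

**Step 8**
Reactants: 13 {5‑iodo‑2‑[(2‑methylbut‑3‑yn‑2‑yl)oxy]phenoxy}tri(propan‑2‑yl)silane
Product: 14 [(6‑iodo‑2,2‑dimethyl‑2H‑chromen‑8‑yl)oxy]tri(propan‑2‑yl)silane
Conditions: PhNEt2, 170 °C
Reagents that add atoms: none
Why: The aromatic propargyl Claisen rearrangement to the only free ortho carbon, followed by enolisation, 1,5‑H shift and oxa‑6π electrocyclisation, should give the 2,2‑dimethyl‑2H‑chromene with iodine at C6 and the silyloxy group at C8.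

**Step 9**
Reactants: 7 1‑{2‑[(3‑methylbut‑2‑en‑1‑yl)oxy]‑4,6‑bis{[tri(propan‑2‑yl)silyl]oxy}phenyl}prop‑2‑yn‑1‑one; 14 [(6‑iodo‑2,2‑dimethyl‑2H‑chromen‑8‑yl)oxy]tri(propan‑2‑yl)silane
Product: 16 7‑hydroxy‑2‑(8‑hydroxy‑2,2‑dimethyl‑2H‑chromen‑6‑yl)‑5‑[(3‑methylbut‑2‑en‑1‑yl)oxy]‑4H‑chromen‑4‑one, via diaryl ynone 15 (not isolated)
Conditions: PdCl2(PPh3)2 (3 mol %), CuI (5 mol %), Et3N, degassed THF, rt; then TBAF (3.3 equiv), THF, 0 °C → rt; AcOH quench
Reagents that add atoms: none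
Why: Pd(0) inserts into the C–I bond of 14, the copper acetylide of the acidic terminal ynone 7 transmetallates and reductive elimination forms the C2–C1′ bond to give 15; fluoride then removes the three silyl groups, the phenoxide ortho to the ketone adds to the alkyne carbon that now carries ring B, and the allenolate is protonated at C3. The closest known reaction types are the Sonogashira coupling of terminal alkynones with aryl iodides and the fluoride‑induced cyclisation of o‑silyloxyaryl ynones to chromones and flavones. Ring C closes in the 6‑endo‑dig mode as an intramolecular oxa‑Michael addition. No stereocentre is formed. The step needs closure through the correct one of the two ortho oxygens, which is secured because the other carries the prenyl group and cannot add; it needs 6‑endo rather than 5‑exo (aurone) closure, which the aprotic medium should favour because only the Michael mode gives a stabilised anion; and it needs the ynone to survive until it is coupled, which is secured because the TIPS ether is stable to Et3N and falls only to fluoride.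

**Step 10**
Reactants: 16 7‑hydroxy‑2‑(8‑hydroxy‑2,2‑dimethyl‑2H‑chromen‑6‑yl)‑5‑[(3‑methylbut‑2‑en‑1‑yl)oxy]‑4H‑chromen‑4‑one
Product: 17 5,7‑dihydroxy‑2‑(8‑hydroxy‑2,2‑dimethyl‑2H‑chromen‑6‑yl)‑8‑(3‑methylbut‑2‑en‑1‑yl)‑4H‑chromen‑4‑one
Conditions: Eu(fod)3 (10 mol %), NaHCO3, PhCl, 85 °C
Reagents that add atoms: none
Why: Eu(III) chelated at C4=O/O5 should promote the aromatic Claisen shift (O5 → C6, giving the 1,1‑dimethylallyl dienone) and the following Cope shift (C6 → C8), and enolisation then gives the 8‑prenyl‑5‑hydroxyflavone, C8 being the only position para to O5.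

**Compound list**

1 | 2,4,6‑trihydroxybenzaldehyde | O=Cc1c(O)cc(O)cc1O | starting material
2 | 2‑hydroxy‑4,6‑bis{[tri(propan‑2‑yl)silyl]oxy}benzaldehyde | O=Cc1c(O)cc(O[Si](C(C)C)(C(C)C)C(C)C)cc1O[Si](C(C)C)(C(C)C)C(C)C | intermediate
3 | 3‑methylbut‑2‑en‑1‑ol (prenol) | CC(C)=CCO | starting material
4 | 2‑[(3‑methylbut‑2‑en‑1‑yl)oxy]‑4,6‑bis{[tri(propan‑2‑yl)silyl]oxy}benzaldehyde | O=Cc1c(OCC=C(C)C)cc(O[Si](C(C)C)(C(C)C)C(C)C)cc1O[Si](C(C)C)(C(C)C)C(C)C | intermediate
5 | ethynylmagnesium bromide | C#C[Mg]Br | starting material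
6 | rac‑1‑{2‑[(3‑methylbut‑2‑en‑1‑yl)oxy]‑4,6‑bis{[tri(propan‑2‑yl)silyl]oxy}phenyl}prop‑2‑yn‑1‑ol | OC(C#C)c1c(OCC=C(C)C)cc(O[Si](C(C)C)(C(C)C)C(C)C)cc1O[Si](C(C)C)(C(C)C)C(C)C | intermediate
7 | 1‑{2‑[(3‑methylbut‑2‑en‑1‑yl)oxy]‑4,6‑bis{[tri(propan‑2‑yl)silyl]oxy}phenyl}prop‑2‑yn‑1‑one | O=C(C#C)c1c(OCC=C(C)C)cc(O[Si](C(C)C)(C(C)C)C(C)C)cc1O[Si](C(C)C)(C(C)C)C(C)C | intermediate
8 | 2‑hydroxy‑5‑iodobenzaldehyde | O=Cc1cc(I)ccc1O | starting material
9 | 3‑chloro‑3‑methylbut‑1‑yne | C#CC(C)(C)Cl | starting material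
10 | 5‑iodo‑2‑[(2‑methylbut‑3‑yn‑2‑yl)oxy]benzaldehyde | O=Cc1cc(I)ccc1OC(C)(C)C#C | intermediate
11 | 5‑iodo‑2‑[(2‑methylbut‑3‑yn‑2‑yl)oxy]phenyl formate | O=COc1cc(I)ccc1OC(C)(C)C#C | intermediate
12 | 5‑iodo‑2‑[(2‑methylbut‑3‑yn‑2‑yl)oxy]phenol | Oc1cc(I)ccc1OC(C)(C)C#C | intermediate
13 | {5‑iodo‑2‑[(2‑methylbut‑3‑yn‑2‑yl)oxy]phenoxy}tri(propan‑2‑yl)silane | CC(C)[Si](Oc1cc(I)ccc1OC(C)(C)C#C)(C(C)C)C(C)C | intermediate
14 | [(6‑iodo‑2,2‑dimethyl‑2H‑chromen‑8‑yl)oxy]tri(propan‑2‑yl)silane | CC1(C)C=Cc2cc(I)cc(O[Si](C(C)C)(C(C)C)C(C)C)c2O1 | intermediate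
15 | 3‑(2,2‑dimethyl‑8‑{[tri(propan‑2‑yl)silyl]oxy}‑2H‑chromen‑6‑yl)‑1‑{2‑[(3‑methylbut‑2‑en‑1‑yl)oxy]‑4,6‑bis{[tri(propan‑2‑yl)silyl]oxy}phenyl}prop‑2‑yn‑1‑one | O=C(C#Cc1cc(O[Si](C(C)C)(C(C)C)C(C)C)c2OC(C)(C)C=Cc2c1)c1c(OCC=C(C)C)cc(O[Si](C(C)C)(C(C)C)C(C)C)cc1O[Si](C(C)C)(C(C)C)C(C)C | intermediate
16 | 7‑hydroxy‑2‑(8‑hydroxy‑2,2‑dimethyl‑2H‑chromen‑6‑yl)‑5‑[(3‑methylbut‑2‑en‑1‑yl)oxy]‑4H‑chromen‑4‑one | CC(C)=CCOc1cc(O)cc2oc(-c3cc(O)c4OC(C)(C)C=Cc4c3)cc(=O)c12 | intermediate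
17 | 5,7‑dihydroxy‑2‑(8‑hydroxy‑2,2‑dimethyl‑2H‑chromen‑6‑yl)‑8‑(3‑methylbut‑2‑en‑1‑yl)‑4H‑chromen‑4‑one | CC(C)=CCc1c(O)cc(O)c2c(=O)cc(-c3cc(O)c4c(c3)C=CC(C)(C)O4)oc12 | target

**Count**

Total steps: 10. Longest linear sequence: 6 steps (steps 1, 2, 3, 4, 9, 10; the B branch, steps 5, 6, 7, 8, 9, 10, is equally long).

**Steps most likely to fail**

Step 9. The terminal ynone may be lost to amine‑induced oligomerisation or alkyne homocoupling before it cross‑couples. Once phenoxides are present, residual Pd(0) may also ionise the aryl prenyl ether and move the prenyl group between oxygens. The fallback joins the fragments one oxidation level lower, where the alkyne is not a Michael acceptor. It sets out from alcohol 6 and iodide 14, which are coupled under the same Pd/Cu catalysis to give the diaryl propargylic alcohol F1. F1 is purified and oxidised with MnO2 to the diaryl ynone 15, now isolated and free of metal. Treatment of 15 with TBAF in THF and an acetic acid quench then returns to the route at 16.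

Step 10. The free phenols may bind the europium catalyst or limit solubility, and the sequence may stop after the first [3,3] shift, giving the 6‑(1,1‑dimethylallyl) isomer instead of the C8 product. The fallback masks the phenols as esters. It sets out from 16, which with Ac2O and pyridine should give the diacetate F2. Eu(fod)3 and NaHCO3 in PhCl at 85 °C should then give the 8‑prenyl‑5‑hydroxy diacetate F3. Methanolysis with K2CO3 in MeOH at rt returns to the route at 17 without exposing the prenyl phenol to acid.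

Step 3. The hindered, electron‑rich aldehyde may add slowly, the ortho silyl group may move to the new alkoxide, and the electron‑rich propargylic alcohol may ionise on work‑up. The fallback reaches the ynone at the acid oxidation level, with no alkoxide next to the silyl ether. It sets out from aldehyde 4. Pinnick oxidation (NaClO2, NaH2PO4, 2‑methylbut‑2‑ene, t‑BuOH/H2O) should give the benzoic acid F4. 1‑Chloro‑N,N,2‑trimethylprop‑1‑en‑1‑amine in CH2Cl2 converts F4 under neutral conditions into the acid chloride F5. A Stille acylation of tributyl(ethynyl)stannane with F5 (PdCl2(PPh3)2, toluene, 60 °C) returns to the route at 7.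

**Further compounds**

F1 | step 9 | 3‑(2,2‑dimethyl‑8‑{[tri(propan‑2‑yl)silyl]oxy}‑2H‑chromen‑6‑yl)‑1‑{2‑[(3‑methylbut‑2‑en‑1‑yl)oxy]‑4,6‑bis{[tri(propan‑2‑yl)silyl]oxy}phenyl}prop‑2‑yn‑1‑ol | OC(C#Cc1cc(O[Si](C(C)C)(C(C)C)C(C)C)c2OC(C)(C)C=Cc2c1)c1c(OCC=C(C)C)cc(O[Si](C(C)C)(C(C)C)C(C)C)cc1O[Si](C(C)C)(C(C)C)C(C)C
F2 | step 10 | 2‑[8‑(acetyloxy)‑2,2‑dimethyl‑2H‑chromen‑6‑yl]‑5‑[(3‑methylbut‑2‑en‑1‑yl)oxy]‑4‑oxo‑4H‑chromen‑7‑yl acetate | CC(C)=CCOc1cc(OC(C)=O)cc2oc(-c3cc(OC(C)=O)c4OC(C)(C)C=Cc4c3)cc(=O)c12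
F3 | step 10 | 2‑[8‑(acetyloxy)‑2,2‑dimethyl‑2H‑chromen‑6‑yl]‑5‑hydroxy‑8‑(3‑methylbut‑2‑en‑1‑yl)‑4‑oxo‑4H‑chromen‑7‑yl acetate | CC(C)=CCc1c(OC(C)=O)cc(O)c2c(=O)cc(-c3cc(OC(C)=O)c4OC(C)(C)C=Cc4c3)oc12
F4 | step 3 | 2‑[(3‑methylbut‑2‑en‑1‑yl)oxy]‑4,6‑bis{[tri(propan‑2‑yl)silyl]oxy}benzoic acid | OC(=O)c1c(OCC=C(C)C)cc(O[Si](C(C)C)(C(C)C)C(C)C)cc1O[Si](C(C)C)(C(C)C)C(C)C
F5 | step 3 | 2‑[(3‑methylbut‑2‑en‑1‑yl)oxy]‑4,6‑bis{[tri(propan‑2‑yl)silyl]oxy}benzoyl chloride | ClC(=O)c1c(OCC=C(C)C)cc(O[Si](C(C)C)(C(C)C)C(C)C)cc1O[Si](C(C)C)(C(C)C)C(C)C
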